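The bicyclo[3.3.1]nonane-2,4,9-trione core has its C9 ketone on bridgehead C5, and C5 carries the ring-B methylene C6. Moving C6 back from C5 to C9 contracts ring B to a cyclopentane and gives a cis-fused hydrindane ketol-dione (C1 prenyl, C8 gem-dimethyl, C7 silyloxy, C9 tertiary alcohol, ring-A 2,4-dione). In the forward sense, trivalent-iodine oxidation of the ring-A dione enolate at C3 makes C5 electrophilic through the C4 enol; the C9 alkoxide then pushes C6 onto C5, forming the C5–C6 bond, ring B and the C9 ketone together. The C7 silyloxy group, taken from (R)-allethrolone, fixes C1 and is later replaced by the endo geranyl group.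

Key step: step 7

Numbering (target numbering, kept for all intermediates): C1 = bridgehead next to C8 (CMe2); C2–C3–C4 = enolised diketone bridge with the aroyl on C3; C5 = second bridgehead; C6 = methylene; C7 = geranyl methine; C9 = bridging ketone. Ring A = C1, C2, C3, C4, C5, C9; ring B = C1, C8, C7, C6, C5, C9. Prenyl = 3-methylbut-2-enyl; TBS = tert-butyldimethylsilyl.

Remarks:
- Assumption: the lipase hydrolyses the (R)-acetate faster, the usual preference for secondary alcohols of this shape.
- Assumption: the 2-methoxy enol ether, which keeps the C4 carbonyl next to C5–H, is the isomer that lithiates at the bridgehead. Methylation of 12 is not expected to be regiospecific, so only this isomer is carried on. Any 4-methoxy regioisomer is removed at the chromatography of step 8 and can be saponified back to 12 with aqueous LiOH and methylated again.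
- Stereochemical bookkeeping: the C7 centre of (R)-allethrolone passes unchanged into 10 and 12. Acylation anti to its silyloxy group gives the C1 configuration of the target, and the bicycle then fixes C5. The exo silyloxy group of 12 is replaced, through the C7 ketone, by the endo geranyl group.
- The target is an enolised triketone whose C2-enol and C4-enol forms interconvert, so step 19 gives the compound as drawn.

Step 1
Reactants: 1 rac-allethrolone (racemic 2-allyl-4-hydroxy-3-methylcyclopent-2-en-1-one)
Product: 2 rac-allethrolone acetate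
Conditions: Ac2O, pyridine, DMAP (cat.), CH2Cl2, 0 °C to rt
Reagents that add atoms: acetic anhydride, CC(=O)OC(C)=O
Why: Nucleophile-catalysed O-acetylation of the secondary alcohol supplies the ester substrate for the enzymatic resolution and touches no stereocentre.

Step 2
Reactants: 2 rac-allethrolone acetate
Product: 3 (R)-allethrolone
Conditions: Burkholderia cepacia lipase, phosphate buffer pH 7, t-BuOMe, 30 °C, stopped near half conversion; chromatography
Reagents that add atoms: none
Why: Lipase-catalysed kinetic resolution by enantioselective ester hydrolysis, in which the (R)-acetate should be cleaved faster so that the (R)-alcohol is separated from unreacted (S)-acetate, which secures the C7 stereocentre of the route.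

Step 3
Reactants: 3 (R)-allethrolone
Product: 4 (R)-2-allyl-4-(tert-butyldimethylsilyloxy)-3-methylcyclopent-2-en-1-one
Conditions: TBSCl, imidazole, DMF, rt
Reagents that add atoms: tert-butyldimethylsilyl chloride, CC(C)(C)[Si](C)(C)Cl
Why: Imidazole-promoted silylation gives a silyl ether that survives the organometallic steps and, unlike an ester, is not lost as a leaving group in the cuprate step.

Step 4
Reactants: 4 (R)-silyl ether of allethrolone
Product: 5 (R)-4-(tert-butyldimethylsilyloxy)-3-methyl-2-prenylcyclopent-2-en-1-one
Conditions: 2-methylbut-2-ene (excess), second-generation Grubbs catalyst RuCl2(=CHPh)(H2IMes)(PCy3) (cat.), CH2Cl2, 40 °C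
Reagents that add atoms: 2-methylbut-2-ene, CC=C(C)C
Why: Olefin cross-metathesis exchanges the terminal =CH2 of the allyl group for =CMe2 with loss of propene, the tetrasubstituted enone alkene being inert to the ruthenium carbene.

Step 5
Reactants: 5 prenyl enone
Product: 6 (4R)-4-(tert-butyldimethylsilyloxy)-3,3-dimethyl-2-prenyl-1-(trimethylsilyloxy)cyclopent-1-ene
Conditions: MeLi, CuI, Et2O, 0 °C; then 5, TMSCl, THF, −78 to −20 °C; Et3N, NaHCO3 (aq)
Reagents that add atoms: lithium dimethylcuprate (made from MeLi and CuI), [Li+].C[Cu-]C; chlorotrimethylsilane, C[Si](C)(C)Cl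
Why: Silyl-chloride-accelerated conjugate addition of the Gilman cuprate places the second methyl on C8 of the tetrasubstituted enone and O-silylation stores the C1=C9 enolate regiochemistry; C8 becomes a CMe2 carbon, so no stereocentre is created and C7 is untouched.

Step 6
Reactants: 6 TMS enol ether; 7 diketene (4-methyleneoxetan-2-one)
Product: 10 cis-fused C7-silyloxy hydrindane ketol-dione (precursor of the key step), via lithium enolate 8 (not isolated), via 2-acetoacetylcyclopentanone 9 (not isolated)
Conditions: MeLi, THF, 0 °C; then 7, −78 to −30 °C; NH4Cl (aq)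
Reagents that add atoms: none
Why: MeLi cleaves the O–Si bond to the regiodefined lithium enolate 8, diketene acylates it at C1 (ring-opening acetoacetylation) to give 9, and the terminal methyl-ketone enolate set free by that ring opening adds to the C9 carbonyl in an intramolecular aldol reaction that can only give the cis ring fusion; the C1 stereocentre is set by attack anti to the C7 silyloxy group, because with that group pseudoequatorial the C8 methyl cis to it is pseudoaxial on the same face and screens it, and C9 follows from C1.

Step 7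
Reactants: 10 cis-fused hydrindane ketol-dione
Product: 12 7-exo-(tert-butyldimethylsilyloxy)-8,8-dimethyl-1-prenylbicyclo[3.3.1]nonane-2,4,9-trione, via C3 phenyliodonium ylide 11 (not isolated)
Conditions: KOH, MeOH, −30 °C; PhI(OAc)2, −30 to 0 °C; dilute HCl work-up
Reagents that add atoms: none
Why: Methanolic KOH gives the ring-A dione enolate, which PhI(OAc)2 converts into the C3 phenyliodonium ylide 11; in its C4=C5 enol form the trivalent-iodine group is a vinylogous leaving group for C5, and the C9 alkoxide then collapses to the ketone while the C9–C6 bond shifts to C5 (SN2′-type semipinacol step) with loss of iodobenzene. The closest known reaction type is the iodane-induced oxidative ring expansion of diketene-derived fused ketol-1,3-diones to bicyclo[3.3.1]nonane-2,4,9-triones. Ring B (C1–C8–C7–C6–C5–C9) is closed by one-carbon enlargement of the cyclopentane through this 1,2-alkyl shift and not by a cyclisation, so neither a bridgehead enolate nor an intermolecular attack on a hindered centre is involved. The new C5 stereocentre is fixed by the cis ring fusion, because C6 can only reach the face of ring A on which it already sits, so C5 follows from C1. The selectivity needed is migration of C6 and not of C1: the exocyclic C9–C6 bond can stand parallel to the C5 p orbital of the enol, whereas the C9–C1 bond lies in ring A near the enol plane and C1 is an electron-poor, acyl-bearing carbon. The secondary silyl ether and the prenyl alkene should be inert to cold methanolic KOH and to the iodane while the far more nucleophilic enolate is present.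

Step 8
Reactants: 12 bicyclic trione
Product: 13 7-exo-(tert-butyldimethylsilyloxy)-2-methoxy-8,8-dimethyl-1-prenylbicyclo[3.3.1]non-2-ene-4,9-dione
Conditions: TMSCHN2, MeOH/toluene, 0 °C to rt; chromatography
Reagents that add atoms: trimethylsilyldiazomethane, C[Si](C)(C)C=[N+]=[N-]
Why: O-Methylation of the vinylogous acid by the diazoalkane (proton transfer, then methyl transfer within the ion pair) takes place on oxygen and not on C3, and the 2-methoxy isomer 13, the one that keeps the C4 carbonyl beside C5–H, is separated by chromatography from the 4-methoxy regioisomer that the second enol oxygen can give.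

Step 9
Reactants: 13 2-methoxy enol ether
Product: 15 7-exo-(tert-butyldimethylsilyloxy)-2-methoxy-8,8-dimethyl-1,5-diprenylbicyclo[3.3.1]non-2-ene-4,9-dione, via C5-lithio enol ether 14 (not isolated)
Conditions: LDA, THF, −78 °C; prenyl bromide, −78 to −20 °C
Reagents that add atoms: prenyl bromide (1-bromo-3-methylbut-2-ene), CC(C)=CCBr
Why: Bridgehead lithiation–alkylation known for methyl enol ethers of bicyclo[3.3.1]nonane-2,4,9-triones: C5–H, flanked by the C4 and C9 carbonyls, is removed by LDA to a pyramidal, inductively stabilised carbanion 14 (no planar enolate is required) that is alkylated by the allylic bromide with retention, the quaternary C5 configuration being dictated by the bicycle.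

Step 10
Reactants: 15 C5-prenylated silyl ether
Product: 16 7-exo-hydroxy-2-methoxy-8,8-dimethyl-1,5-diprenylbicyclo[3.3.1]non-2-ene-4,9-dione
Conditions: HF·pyridine, pyridine, THF, 0 °C to rt
Reagents that add atoms: none
Why: Fluoride-mediated Si–O cleavage frees the exo C7 alcohol under mild, non-aqueous conditions that leave the methyl enol ether and the prenyl groups intact, without inversion at C7.

Step 11
Reactants: 16 C7 alcohol
Product: 17 2-methoxy-8,8-dimethyl-1,5-diprenylbicyclo[3.3.1]non-2-ene-4,7,9-trione
Conditions: Dess–Martin periodinane, NaHCO3, CH2Cl2, rt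
Reagents that add atoms: none
Why: Dess–Martin oxidation under buffered, neutral conditions converts the hindered secondary alcohol into the C7 ketone without touching the alkenes, which erases the sacrificial C7 stereocentre.

Step 12
Reactants: 17 C7 ketone
Product: 18 2-methoxy-8,8-dimethyl-7-methylene-1,5-diprenylbicyclo[3.3.1]non-2-ene-4,9-dione
Conditions: Ph3PCH3Br, KOtBu, toluene, rt; then 17, 80 °C
Reagents that add atoms: methyltriphenylphosphonium bromide (as its ylide), C[P+](c1ccccc1)(c1ccccc1)c1ccccc1.[Br-]
Why: Wittig methylenation with salt-free Ph3P=CH2 at elevated temperature is reliable for hindered α,α-disubstituted cyclohexanones, and only C7 should react because the C9 ketone is screened by two quaternary bridgeheads and the C4 carbonyl is a deactivated vinylogous ester.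

Step 13
Reactants: 19 6-methylhept-5-en-2-one
Product: 21 6-methylhept-5-en-1-yne, via enol diethyl phosphate 20 (not isolated)
Conditions: LDA, THF, −78 °C; ClP(O)(OEt)2, −78 °C to rt; then LDA (2.3 equiv), −78 °C to rt; H2O
Reagents that add atoms: none
Why: Kinetic deprotonation at the methyl group and O-phosphorylation give the terminal enol phosphate 20, from which excess LDA eliminates phosphate to give the terminal alkyne (methyl ketone to alkyne conversion through an enol phosphate), the trisubstituted alkene being inert.

Step 14
Reactants: 21 6-methylhept-5-en-1-yne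
Product: 23 (E)-1-iodo-2,6-dimethylhepta-1,5-diene, via alkenyldimethylalane 22 (not isolated)
Conditions: Me3Al, Cp2ZrCl2, CH2Cl2, 0 °C to rt; then I2, THF, −30 to 0 °C
Reagents that add atoms: trimethylaluminium, C[Al](C)C; iodine, II
Why: Zirconium-catalysed carboalumination (Negishi) adds methyl and aluminium syn across the terminal alkyne with aluminium at the terminus, and iodinolysis of the C–Al bond with retention gives the E alkenyl iodide, the geometry needed for the geranyl chain.

Step 15
Reactants: 18 C7 methylene compound; 23 (E)-alkenyl iodide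
Product: 25 7-endo-geranyl-2-methoxy-8,8-dimethyl-1,5-diprenylbicyclo[3.3.1]non-2-ene-4,9-dione, via B-alkyl-9-BBN 24 (not isolated)
Conditions: 9-BBN-H dimer, THF, 0 °C to rt; then 23, Pd(dppf)Cl2 (cat.), AsPh3, Cs2CO3, DMF/H2O, rt
Reagents that add atoms: none
Why: Hydroboration followed by B-alkyl Suzuki–Miyaura coupling: 9-BBN adds boron to the terminal carbon of the 1,1-disubstituted alkene (the prenyl alkenes and the shielded carbonyls react far more slowly) and delivers hydrogen to C7 from the open exo face, since ring A covers the endo face, so the new CH2 group is endo; alkylborane 24 then couples with iodide 23 at zerovalent palladium with retention of the E geometry.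

Step 16
Reactants: 26 3-hydroxybenzoic acid
Product: 27 tert-butyldimethylsilyl 3-(tert-butyldimethylsilyloxy)benzoate
Conditions: TBSCl (2.2 equiv), imidazole, DMF, rt
Reagents that add atoms: tert-butyldimethylsilyl chloride, CC(C)(C)[Si](C)(C)Cl
Why: Silylation of both the phenol and the carboxylic acid masks the phenol as an ether inert to the lithiated enol ether and provides a silyl ester for neutral conversion into the acid chloride.

Step 17
Reactants: 27 bis-silylated 3-hydroxybenzoic acid
Product: 28 3-(tert-butyldimethylsilyloxy)benzoyl chloride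
Conditions: (COCl)2, DMF (cat.), CH2Cl2, 0 °C to rt
Reagents that add atoms: oxalyl chloride, O=C(Cl)C(Cl)=O
Why: The chloroiminium reagent formed from oxalyl chloride and DMF converts the silyl ester directly into the acid chloride with loss of TBSCl, CO and CO2 and without free HCl, so the aryl silyl ether survives.

Step 18
Reactants: 25 geranyl enol ether; 28 aroyl chloride
Product: 30 3-[3-(tert-butyldimethylsilyloxy)benzoyl]-7-endo-geranyl-2-methoxy-8,8-dimethyl-1,5-diprenylbicyclo[3.3.1]non-2-ene-4,9-dione, via C3-lithio enol ether 29 (not isolated)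
Conditions: 2,2,6,6-tetramethylpiperidine, n-BuLi, THF, 0 °C; 25, −78 °C; then 28, −78 to −40 °C
Reagents that add atoms: none
Why: Vinyl lithiation–acylation known for methyl enol ethers of bicyclic triones: with both bridgeheads quaternary, the hindered amide base removes the C3 vinylic proton between the C4 carbonyl and the methoxy-bearing C2, and alkenyllithium 29 is C-acylated by the aroyl chloride at low temperature without affecting any stereocentre.

Step 19
Reactants: 30 protected target
Product: 31 CNP0290731.1
Conditions: LiOH, dioxane/H2O, 90 °C; then 1 M HCl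
Reagents that add atoms: lithium hydroxide, [Li+].[OH-]
Why: Hydroxide adds to C2 of the doubly acyl-activated β-methoxy enone and expels methoxide (vinylogous ester saponification) and also cleaves the aryl silyl ether at silicon, so that acidification releases the enolised triketone and the free phenol in one operation; C1 and C5 are quaternary and C7 is not acidic, so no stereocentre can epimerise.

Compound list
1 | rac-allethrolone | C=CCC1=C(C)C(O)CC1=O | starting material
2 | rac-allethrolone acetate | C=CCC1=C(C)C(OC(C)=O)CC1=O | intermediate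
3 | (R)-allethrolone | C=CCC1=C(C)[C@H](O)CC1=O | intermediate
4 | (R)-2-allyl-4-(tert-butyldimethylsilyloxy)-3-methylcyclopent-2-en-1-one | C=CCC1=C(C)[C@H](O[Si](C)(C)C(C)(C)C)CC1=O | intermediate
5 | (R)-4-(tert-butyldimethylsilyloxy)-3-methyl-2-prenylcyclopent-2-en-1-one | CC(C)=CCC1=C(C)[C@H](O[Si](C)(C)C(C)(C)C)CC1=O | intermediate
6 | (4R)-4-(tert-butyldimethylsilyloxy)-3,3-dimethyl-2-prenyl-1-(trimethylsilyloxy)cyclopent-1-ene | CC(C)=CCC1=C(O[Si](C)(C)C)C[C@@H](O[Si](C)(C)C(C)(C)C)C1(C)C | intermediate
7 | diketene | C=C1CC(=O)O1 | starting material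
8 | lithium enolate of (4R)-4-(tert-butyldimethylsilyloxy)-3,3-dimethyl-2-prenylcyclopentanone (not isolated) | CC(C)=CCC1=C(O[Li])C[C@@H](O[Si](C)(C)C(C)(C)C)C1(C)C | intermediate
9 | 2-acetoacetyl-4-(tert-butyldimethylsilyloxy)-3,3-dimethyl-2-prenylcyclopentanone, acetoacetyl trans to the silyloxy group (not isolated) | CC(C)=CC[C@@]1(C(=O)CC(C)=O)C(=O)C[C@@H](O[Si](C)(C)C(C)(C)C)C1(C)C | intermediate
10 | cis-fused hydrindane ketol-dione: C9 tertiary alcohol and C1 prenyl at the ring fusion, C2 and C4 ketones, C8 gem-dimethyl, C7 OTBS cis to the C1 prenyl group | CC(C)=CC[C@@]12C(=O)CC(=O)C[C@]1(O)C[C@@H](O[Si](C)(C)C(C)(C)C)C2(C)C | intermediate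
11 | C3 phenyliodonium ylide of 10 (not isolated) | CC(C)=CC[C@@]12C(=O)C([I+]c3ccccc3)=C([O-])C[C@]1(O)C[C@@H](O[Si](C)(C)C(C)(C)C)C2(C)C | intermediate
12 | 7-exo-(tert-butyldimethylsilyloxy)-8,8-dimethyl-1-prenylbicyclo[3.3.1]nonane-2,4,9-trione | CC(C)(C)[Si](C)(C)O[C@@H]1C[C@@H]2C(=O)[C@@](CC=C(C)C)(C(=O)CC2=O)C1(C)C | intermediate
13 | 7-exo-(tert-butyldimethylsilyloxy)-2-methoxy-8,8-dimethyl-1-prenylbicyclo[3.3.1]non-2-ene-4,9-dione | CC(C)(C)[Si](C)(C)O[C@@H]1C[C@@H]2C(=O)[C@@](CC=C(C)C)(C(OC)=CC2=O)C1(C)C | intermediate
14 | C5-lithio derivative of 13 (not isolated) | CC(C)(C)[Si](C)(C)O[C@@H]1C[C@]2([Li])C(=O)[C@@](CC=C(C)C)(C(OC)=CC2=O)C1(C)C | intermediate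
15 | 7-exo-(tert-butyldimethylsilyloxy)-2-methoxy-8,8-dimethyl-1,5-diprenylbicyclo[3.3.1]non-2-ene-4,9-dione | CC(C)(C)[Si](C)(C)O[C@@H]1C[C@]2(CC=C(C)C)C(=O)[C@@](CC=C(C)C)(C(OC)=CC2=O)C1(C)C | intermediate
16 | 7-exo-hydroxy-2-methoxy-8,8-dimethyl-1,5-diprenylbicyclo[3.3.1]non-2-ene-4,9-dione | O[C@@H]1C[C@]2(CC=C(C)C)C(=O)[C@@](CC=C(C)C)(C(OC)=CC2=O)C1(C)C | intermediate
17 | 2-methoxy-8,8-dimethyl-1,5-diprenylbicyclo[3.3.1]non-2-ene-4,7,9-trione | O=C1C[C@]2(CC=C(C)C)C(=O)[C@@](CC=C(C)C)(C(OC)=CC2=O)C1(C)C | intermediate
18 | 2-methoxy-8,8-dimethyl-7-methylene-1,5-diprenylbicyclo[3.3.1]non-2-ene-4,9-dione | C=C1C[C@]2(CC=C(C)C)C(=O)[C@@](CC=C(C)C)(C(OC)=CC2=O)C1(C)C | intermediate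
19 | 6-methylhept-5-en-2-one | CC(C)=CCCC(C)=O | starting material
20 | diethyl 6-methylhepta-1,5-dien-2-yl phosphate (not isolated) | CC(C)=CCCC(=C)OP(=O)(OCC)OCC | intermediate
21 | 6-methylhept-5-en-1-yne | CC(C)=CCCC#C | intermediate
22 | (E)-(2,6-dimethylhepta-1,5-dienyl)dimethylalane (not isolated) | CC(C)=CCC/C(C)=C/[Al](C)C | intermediate
23 | (E)-1-iodo-2,6-dimethylhepta-1,5-diene | CC(C)=CCC/C(C)=C/I | intermediate
24 | B-alkyl-9-BBN from 18, boron on the endo C7–CH2 group (not isolated) | C(B1C2CCCC1CCC2)[C@H]3C[C@]4(CC=C(C)C)C(=O)[C@@](CC=C(C)C)(C(OC)=CC4=O)C3(C)C | intermediate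
25 | 7-endo-geranyl-2-methoxy-8,8-dimethyl-1,5-diprenylbicyclo[3.3.1]non-2-ene-4,9-dione | CC(C)=CCC/C(C)=C/C[C@H]1C[C@]2(CC=C(C)C)C(=O)[C@@](CC=C(C)C)(C(OC)=CC2=O)C1(C)C | intermediate
26 | 3-hydroxybenzoic acid | OC(=O)c1cccc(O)c1 | starting material
27 | tert-butyldimethylsilyl 3-(tert-butyldimethylsilyloxy)benzoate | CC(C)(C)[Si](C)(C)OC(=O)c1cccc(O[Si](C)(C)C(C)(C)C)c1 | intermediate
28 | 3-(tert-butyldimethylsilyloxy)benzoyl chloride | CC(C)(C)[Si](C)(C)Oc1cccc(C(Cl)=O)c1 | intermediate
29 | C3-lithio derivative of 25 (not isolated) | CC(C)=CCC/C(C)=C/C[C@H]1C[C@]2(CC=C(C)C)C(=O)[C@@](CC=C(C)C)(C(OC)=C([Li])C2=O)C1(C)C | intermediate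
30 | 3-[3-(tert-butyldimethylsilyloxy)benzoyl]-7-endo-geranyl-2-methoxy-8,8-dimethyl-1,5-diprenylbicyclo[3.3.1]non-2-ene-4,9-dione | CC(C)=CCC/C(C)=C/C[C@H]1C[C@]2(CC=C(C)C)C(=O)[C@@](CC=C(C)C)(C(OC)=C(C(=O)c3cccc(O[Si](C)(C)C(C)(C)C)c3)C2=O)C1(C)C | intermediate
31 | CNP0290731.1: 7-endo-geranyl-4-hydroxy-3-(3-hydroxybenzoyl)-8,8-dimethyl-1,5-diprenylbicyclo[3.3.1]non-3-ene-2,9-dione | CC(C)=CCC/C(C)=C/C[C@H]1C[C@]2(CC=C(C)C)C(=O)[C@@](CC=C(C)C)(C(=O)C(C(=O)c3cccc(O)c3)=C2O)C1(C)C | target

Total steps: 19 (15 in the main line, 2 for alkenyl iodide 23, 2 for acid chloride 28).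
Longest linear sequence: 15 steps (steps 1–12, 15, 18, 19).

Steps most likely to fail

1. Step 7. The 1,2-shift of C6 may be slower than other decay paths of ylide 11 (methanolysis at C3, retro-aldol opening of the ketol), because a methylene carrying a β-silyloxy group is a weak migrating group. Fallback, from 10 back to 13: C5 is made the electrophilic centre directly. Ketol-dione 10 is O-methylated with TMSCHN2 and the 2-methoxy vinylogous ester of the ketol F1 is isolated. Its dianion (LDA, 2.2 equiv, THF, −78 °C; C9 alkoxide and C5 α′-enolate) is brominated with N-bromosuccinimide on the face syn to the C9 oxygen to give the 5-bromo ketol F2, in which bromine is anti to the C9–C6 bond. AgBF4 with 2,6-di-tert-butylpyridine in CH2Cl2 then triggers a silver-assisted halohydrin semipinacol shift, C6 displacing bromide from the rear, which gives enol ether 13 and bypasses 12.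

2. Step 6. Diketene may acylate the hindered tetrasubstituted enolate on oxygen instead of forming the C1–C2 bond next to the gem-dimethyl carbon. Fallback, from 6 back to 10: enolate 8 (from 6 and MeLi) is added at −78 °C to 2-(2-methyl-1,3-dioxolan-2-yl)acetaldehyde F3, itself made by i-Bu2AlH reduction of commercial ethyl 2-(2-methyl-1,3-dioxolan-2-yl)acetate. An aldehyde can only react at carbon, so this aldol addition gives the β-hydroxy ketone F4. Dess–Martin oxidation gives the β-diketone ketal F5, PPTS in wet acetone removes the dioxolane to give triketone 9, and K2CO3 in MeOH closes 9 to 10.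

3. Step 15. The dialkylborane may reduce the C4 vinylogous ester carbonyl while the hindered alkene reacts slowly, and transmetalation of the β-branched endo alkylborane may be sluggish. Fallback, from 18 back to 25: RhCl(PPh3)3-catalysed hydroboration with catecholborane, which is alkene-selective in the presence of ketones and still delivers hydrogen to the exo face, gives the primary alkyl catechol boronate F6. KHF2 in aqueous MeOH converts it into the potassium alkyltrifluoroborate F7, which is purified and coupled with alkenyl iodide 23 (Pd(dppf)Cl2, Cs2CO3, toluene/H2O, 80 °C) to give 25.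

Further compounds
F1 | step 7 | 2-methoxy vinylogous ester of ketol-dione 10 | CC(C)=CC[C@@]12C(OC)=CC(=O)C[C@]1(O)C[C@@H](O[Si](C)(C)C(C)(C)C)C2(C)C
F2 | step 7 | 5-bromo derivative of F1, bromine cis to the C9 hydroxyl | CC(C)=CC[C@@]12C(OC)=CC(=O)[C@@H](Br)[C@]1(O)C[C@@H](O[Si](C)(C)C(C)(C)C)C2(C)C
F3 | step 6 | 2-(2-methyl-1,3-dioxolan-2-yl)acetaldehyde | CC1(CC=O)OCCO1
F4 | step 6 | aldol adduct of enolate 8 and F3 (carbinol epimers) | CC(C)=CC[C@@]1(C(O)CC2(C)OCCO2)C(=O)C[C@@H](O[Si](C)(C)C(C)(C)C)C1(C)C
F5 | step 6 | β-diketone ketal from oxidation of F4 | CC(C)=CC[C@@]1(C(=O)CC2(C)OCCO2)C(=O)C[C@@H](O[Si](C)(C)C(C)(C)C)C1(C)C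
F6 | step 15 | alkyl catechol boronate from 18, boron on the endo C7–CH2 group | C(B1Oc2ccccc2O1)[C@H]3C[C@]4(CC=C(C)C)C(=O)[C@@](CC=C(C)C)(C(OC)=CC4=O)C3(C)C
F7 | step 15 | potassium alkyltrifluoroborate from F6 | [K+].F[B-](F)(F)C[C@H]1C[C@]2(CC=C(C)C)C(=O)[C@@](CC=C(C)C)(C(OC)=CC2=O)C1(C)C
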